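**Plan**
Cuts, in retrosynthetic order: (i) the helpers, namely three C=C bonds and two O-benzyl groups, all removed forward by one hydrogenation; (ii) O1–C2 and C4–C4a of the pyran ring on the acyl-bearing ring A (retro oxa-6π / [1,5]-H / [3,3]), back to an O4'-(1,1-dimethylpropargyl) ether; (iii) Cα=Cβ (Claisen–Schmidt); (iv) each O–CMe2 bond, back to 3-chloro-3-methylbut-1-yne.
Forward order: pyran on ring B (step 2), chain joined (step 5), pyran on ring A closed last (step 6), global hydrogenation/hydrogenolysis (step 7).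
Enabling feature: ring A (C1' = acyl carbon) is symmetric about its C1'–C4' axis, so C3' and C5' are equivalent. O4' is the only non-chelated and the most acidic oxygen, and the ring atoms O1–C2(Me)2–C3–C4 map exactly onto O–CMe2–C≡CH.
The C5 unit is therefore hung on O4' first and O2'/O6' are blocked as benzyl ethers. Heat then moves the carbon terminus to C3' and returns O4' to CMe2, so only the 6-acyl-5,7-dioxygenated ring system can form, not the 8-acyl isomer.
Stereochemistry: none to set. The E-enone and the transient sp3 centre of the cascade are erased.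

Key step: step 6

Remark: the target SMILES holds no stereocentre and no stereogenic double bond, so the compound is achiral and needs no stereocontrol. Primed locants refer to ring A; O1–C8a is the chroman numbering.

Step 1
Reactants: 1 4-hydroxybenzaldehyde; 2 3-chloro-3-methylbut-1-yne
Product: 3 4-[(2-methylbut-3-yn-2-yl)oxy]benzaldehyde
Conditions: 2 (1.3 equiv), DBU (1.4 equiv), CuCl2·2H2O (1 mol %), MeCN, 0 °C to rt, N2
Reagents that add atoms: none
Why: Copper-catalysed propargylic etherification, in which a copper acetylide-derived electrophile lets the phenoxide attack the tertiary carbon where a plain SN2 reaction is impossible.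

Step 2
Reactants: 3 4-[(2-methylbut-3-yn-2-yl)oxy]benzaldehyde
Product: 7 2,2-dimethyl-2H-chromene-6-carbaldehyde, via allenyl dienone 4 (not isolated), via allenylphenol 5 (not isolated), via o-quinone methide 6 (not isolated)
Conditions: PhNEt2, 190 °C, Ar
Reagents that add atoms: none
Why: Aromatic propargyl Claisen rearrangement, enolisation, [1,5]-H shift and oxa-6π electrocyclisation form the standard thermal route from aryl 1,1-dimethylpropargyl ethers to 2,2-dimethyl-2H-chromenes, and the two ortho positions are equivalent.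

Step 3
Reactants: 8 1-(2,4,6-trihydroxyphenyl)ethanone (dried monohydrate); 2 3-chloro-3-methylbut-1-yne
Product: 9 1-{2,6-dihydroxy-4-[(2-methylbut-3-yn-2-yl)oxy]phenyl}ethanone
Conditions: 2 (1.1 equiv), DBU (1.05 equiv), CuCl2·2H2O (1 mol %), MeCN, −5 to 0 °C, N2
Reagents that add atoms: none
Why: In the same copper-catalysed propargylic etherification, one equivalent of base ionises only O4, which is para to the acetyl group, non-chelated and most acidic, while O2 and O6 stay hydrogen-bonded to the carbonyl group.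

Step 4
Reactants: 9 1-{2,6-dihydroxy-4-[(2-methylbut-3-yn-2-yl)oxy]phenyl}ethanone
Product: 10 1-{2,6-bis(benzyloxy)-4-[(2-methylbut-3-yn-2-yl)oxy]phenyl}ethanone
Conditions: BnBr (2.5 equiv), K2CO3 (3 equiv), Bu4NI (cat.), DMF, 50 °C
Reagents that add atoms: benzyl bromide, BrCc1ccccc1
Why: Williamson etherification of both chelated phenols in a dipolar aprotic solvent, run well below the onset temperature of the propargyl Claisen rearrangement.

Step 5
Reactants: 10 1-{2,6-bis(benzyloxy)-4-[(2-methylbut-3-yn-2-yl)oxy]phenyl}ethanone; 7 2,2-dimethyl-2H-chromene-6-carbaldehyde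
Product: 11 (E)-1-{2,6-bis(benzyloxy)-4-[(2-methylbut-3-yn-2-yl)oxy]phenyl}-3-(2,2-dimethyl-2H-chromen-6-yl)prop-2-en-1-one
Conditions: KOH (50 % aq.), EtOH, rt
Reagents that add atoms: none
Why: Claisen–Schmidt condensation of the only enolisable partner with a non-enolisable aldehyde gives the E-enone by E1cB loss of water, and with no free 2'-OH no flavanone can form.

Step 6
Reactants: 11 (E)-1-{2,6-bis(benzyloxy)-4-[(2-methylbut-3-yn-2-yl)oxy]phenyl}-3-(2,2-dimethyl-2H-chromen-6-yl)prop-2-en-1-one
Product: 15 (E)-1-[5,7-bis(benzyloxy)-2,2-dimethyl-2H-chromen-6-yl]-3-(2,2-dimethyl-2H-chromen-6-yl)prop-2-en-1-one, via allenyl dienone 12 (not isolated), via allenylphenol 13 (not isolated), via o-quinone methide 14 (not isolated)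
Conditions: PhNEt2, 150 °C, Ar, BHT (cat.)
Reagents that add atoms: none
Why: Heat triggers an aromatic propargyl Claisen [3,3] shift that breaks O4'–CMe2 and joins the alkyne terminus to C3' (the future C4–C4a bond) to give dienone 12, which enolises to allenylphenol 13; a [1,5]-H shift from O4'–H to the central allene carbon gives the (Z)-o-quinone methide 14, and a thermal disrotatory oxa-6π electrocyclisation forms O1–C2 and restores aromaticity. The closest known reaction type is the thermal conversion of aryl 1,1-dimethylpropargyl ethers into 2,2-dimethyl-2H-chromenes, as in step 2. The only ring closed is the six-membered pyran, by 6π electrocyclic closure of the oxatriene O4'=C4'–C3'=CH–CH=CMe2, and the gem-dimethyl terminus both accelerates the [3,3] shift and excludes the competing path to an aromatic benzofuran. No stereocentre persists, since C3' of 12 is transient and 15 keeps only the E-enone. Regiocontrol is needed in two senses: C3' and C5' are equivalent through the local symmetry of the 2',6'-bis(benzyloxy)-4'-oxy ring, so the [3,3] shift has one outcome, and O4' is the only oxygen able to become the quinone methide carbonyl because O2' and O6' are benzylated, so only the 6-acyl and not the 8-acyl chromene can form. The enone, the benzyl ethers and the ring-B chromene (made at higher temperature in step 2) should be inert at this temperature.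

Step 7
Reactants: 15 (E)-1-[5,7-bis(benzyloxy)-2,2-dimethyl-2H-chromen-6-yl]-3-(2,2-dimethyl-2H-chromen-6-yl)prop-2-en-1-one
Product: 16 1-(5,7-dihydroxy-2,2-dimethylchroman-6-yl)-3-(2,2-dimethylchroman-6-yl)propan-1-one
Conditions: H2 (1 atm), 10 % Pd/C, EtOAc–MeOH, rt
Reagents that add atoms: none
Why: Heterogeneous catalytic hydrogenation saturates the enone C=C and both chromene C3=C4 bonds and hydrogenolyses both benzyl ethers in one operation, while the chelated 2,6-dihydroxyaryl ketone that results resists further reduction and no stereocentre is created.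

**Compound list**
1 | 4-hydroxybenzaldehyde | O=Cc1ccc(O)cc1 | starting material
2 | 3-chloro-3-methylbut-1-yne | C#CC(C)(C)Cl | starting material
3 | 4-[(2-methylbut-3-yn-2-yl)oxy]benzaldehyde | C#CC(C)(C)Oc1ccc(C=O)cc1 | intermediate
4 | 3-(3-methylbuta-1,2-dien-1-yl)-4-oxocyclohexa-1,5-diene-1-carbaldehyde (racemic, transient) | O=CC1=CC(C=C=C(C)C)C(=O)C=C1 | intermediate
5 | 4-hydroxy-3-(3-methylbuta-1,2-dien-1-yl)benzaldehyde | CC(C)=C=Cc1cc(C=O)ccc1O | intermediate
6 | (3Z)-3-(3-methylbut-2-en-1-ylidene)-4-oxocyclohexa-1,5-diene-1-carbaldehyde | CC(C)=C/C=C1\C(=O)C=CC(C=O)=C1 | intermediate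
7 | 2,2-dimethyl-2H-chromene-6-carbaldehyde | CC1(C)C=Cc2cc(C=O)ccc2O1 | intermediate
8 | 1-(2,4,6-trihydroxyphenyl)ethanone | CC(=O)c1c(O)cc(O)cc1O | starting material
9 | 1-{2,6-dihydroxy-4-[(2-methylbut-3-yn-2-yl)oxy]phenyl}ethanone | CC(=O)c1c(O)cc(OC(C)(C)C#C)cc1O | intermediate
10 | 1-{2,6-bis(benzyloxy)-4-[(2-methylbut-3-yn-2-yl)oxy]phenyl}ethanone | CC(=O)c1c(OCc2ccccc2)cc(OC(C)(C)C#C)cc1OCc1ccccc1 | intermediate
11 | (E)-1-{2,6-bis(benzyloxy)-4-[(2-methylbut-3-yn-2-yl)oxy]phenyl}-3-(2,2-dimethyl-2H-chromen-6-yl)prop-2-en-1-one | C#CC(C)(C)Oc1cc(OCc2ccccc2)c(C(=O)/C=C/c2ccc3c(c2)C=CC(C)(C)O3)c(OCc2ccccc2)c1 | intermediate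
12 | 3,5-bis(benzyloxy)-4-[(E)-3-(2,2-dimethyl-2H-chromen-6-yl)acryloyl]-6-(3-methylbuta-1,2-dien-1-yl)cyclohexa-2,4-dien-1-one (racemic, transient) | O=C1C=C(OCc2ccccc2)C(C(=O)/C=C/c2ccc3c(c2)C=CC(C)(C)O3)=C(OCc2ccccc2)C1C=C=C(C)C | intermediate
13 | (E)-1-[2,6-bis(benzyloxy)-4-hydroxy-3-(3-methylbuta-1,2-dien-1-yl)phenyl]-3-(2,2-dimethyl-2H-chromen-6-yl)prop-2-en-1-one | CC(C)=C=Cc1c(O)cc(OCc2ccccc2)c(C(=O)/C=C/c2ccc3c(c2)C=CC(C)(C)O3)c1OCc1ccccc1 | intermediate
14 | (6Z)-3,5-bis(benzyloxy)-4-[(E)-3-(2,2-dimethyl-2H-chromen-6-yl)acryloyl]-6-(3-methylbut-2-en-1-ylidene)cyclohexa-2,4-dien-1-one | CC(C)=C/C=C1\C(=O)C=C(OCc2ccccc2)C(C(=O)/C=C/c2ccc3c(c2)C=CC(C)(C)O3)=C1OCc1ccccc1 | intermediate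
15 | (E)-1-[5,7-bis(benzyloxy)-2,2-dimethyl-2H-chromen-6-yl]-3-(2,2-dimethyl-2H-chromen-6-yl)prop-2-en-1-one | CC1(C)C=Cc2c(O1)cc(OCc1ccccc1)c(C(=O)/C=C/c1ccc3c(c1)C=CC(C)(C)O3)c2OCc1ccccc1 | intermediate
16 | 1-(5,7-dihydroxy-2,2-dimethylchroman-6-yl)-3-(2,2-dimethylchroman-6-yl)propan-1-one | CC1(C)CCc2cc(CCC(=O)c3c(O)cc4c(c3O)CCC(C)(C)O4)ccc2O1 | target

Total step count: 7. Longest linear sequence: 5 steps (3, 4, 5, 6, 7; the branch 1, 2, 5, 6, 7 is equally long).

**Steps most likely to fail**

Step 6. Heterolysis or elimination at the tertiary propargylic C–O bond, or slow thermal decay of the enone, may outrun the [3,3] shift. The fallback sets out from 11 and returns at 15; it separates C–C bond formation from ring closure.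
- Semi-hydrogenation of the alkyne (H2, Lindlar catalyst, quinoline, EtOAc) should give the 1,1-dimethylallyl ether (E)-1-{2,6-bis(benzyloxy)-4-[(2-methylbut-3-en-2-yl)oxy]phenyl}-3-(2,2-dimethyl-2H-chromen-6-yl)prop-2-en-1-one F1.
- Its aromatic allyl Claisen rearrangement runs at much lower temperature (toluene, 110 °C) and should give the ortho-prenylphenol (E)-1-[2,6-bis(benzyloxy)-4-hydroxy-3-(3-methylbut-2-en-1-yl)phenyl]-3-(2,2-dimethyl-2H-chromen-6-yl)prop-2-en-1-one F2.
- DDQ in benzene at reflux then dehydrogenates the prenylphenol to the same quinone methide 14, which closes to 15.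

Step 3. Site selectivity may be poor: alkylation at a chelated oxygen, double alkylation, or C-propargylation of the very electron-rich ring. The fallback sets out from 8 and returns at 10; the tertiary electrophile then meets a substrate with a single free phenol.
- MOMCl (1 equiv) and iPr2NEt in CH2Cl2 at 0 °C should cap the non-chelated oxygen to give 1-[2,6-dihydroxy-4-(methoxymethoxy)phenyl]ethanone F3.
- BnBr and K2CO3 in DMF should give 1-[2,6-bis(benzyloxy)-4-(methoxymethoxy)phenyl]ethanone F4.
- Catalytic HCl in MeOH at 40 °C should free 1-[2,6-bis(benzyloxy)-4-hydroxyphenyl]ethanone F5.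
- F5 is etherified with 2 under the conditions of step 1 to give 10.

Step 7. Chemoselectivity of the global reduction may fail: the aryl ketone could be over-reduced before debenzylation sets up the chelate, or the ring-A chromene flanked by a benzyloxy group could be saturated incompletely. The fallback sets out from 15 and returns at 16; it splits the reduction into two chemoselective events.
- Homogeneous hydrogenation (H2, RhCl(PPh3)3, benzene–EtOH) touches only the three C=C bonds and should give 1-[5,7-bis(benzyloxy)-2,2-dimethylchroman-6-yl]-3-(2,2-dimethylchroman-6-yl)propan-1-one F6.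
- Transfer hydrogenolysis (Pd(OH)2/C, cyclohexa-1,4-diene, EtOH) then removes the benzyl groups to give 16.

**Further compounds**
F1 | step 6 | (E)-1-{2,6-bis(benzyloxy)-4-[(2-methylbut-3-en-2-yl)oxy]phenyl}-3-(2,2-dimethyl-2H-chromen-6-yl)prop-2-en-1-one | C=CC(C)(C)Oc1cc(OCc2ccccc2)c(C(=O)/C=C/c2ccc3c(c2)C=CC(C)(C)O3)c(OCc2ccccc2)c1
F2 | step 6 | (E)-1-[2,6-bis(benzyloxy)-4-hydroxy-3-(3-methylbut-2-en-1-yl)phenyl]-3-(2,2-dimethyl-2H-chromen-6-yl)prop-2-en-1-one | CC(C)=CCc1c(O)cc(OCc2ccccc2)c(C(=O)/C=C/c2ccc3c(c2)C=CC(C)(C)O3)c1OCc1ccccc1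
F3 | step 3 | 1-[2,6-dihydroxy-4-(methoxymethoxy)phenyl]ethanone | CC(=O)c1c(O)cc(OCOC)cc1O
F4 | step 3 | 1-[2,6-bis(benzyloxy)-4-(methoxymethoxy)phenyl]ethanone | CC(=O)c1c(OCc2ccccc2)cc(OCOC)cc1OCc1ccccc1
F5 | step 3 | 1-[2,6-bis(benzyloxy)-4-hydroxyphenyl]ethanone | CC(=O)c1c(OCc2ccccc2)cc(O)cc1OCc1ccccc1
F6 | step 7 | 1-[5,7-bis(benzyloxy)-2,2-dimethylchroman-6-yl]-3-(2,2-dimethylchroman-6-yl)propan-1-one | CC1(C)CCc2c(O1)cc(OCc1ccccc1)c(C(=O)CCc1ccc3c(c1)CCC(C)(C)O3)c2OCc1ccccc1
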